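**Plan**

- **Retrosynthesis:** The CH2OH groups on C-3 and C-4 go back to methyl esters. Both ring C–O bonds (O-1–C-2 and O-1–C-5) are then cut and C-2 is joined to C-5. This contracts the oxolane to an all-trans cyclobutane, the head-to-head photodimer of methyl sinapate. Cutting its α–α' and β–β' bonds leaves two sinapic acid units held on a C2-symmetric diol.
- **Enabling feature:** C-2 and C-5 of the oxolane ring are benzylic carbons para to the free OH of a syringyl ring, so each is a latent quinone methide carbon. The C-3–C-4 bond with its trans substituents is the α–α' bond of a sinapate dimer.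
- **Forward order:** The cyclobutane forms first, inside a ten-membered dilactone, and is released from the template. The four-membered ring is opened oxidatively, the oxolane closes around one molecule of water, and the esters are reduced last.
- **Stereochemistry:** C-3 and C-4 come from the photocycloaddition. They are steered by threitol acetonide and secured by separation of diastereomers. C-2 and C-5 are set in the ring expansion, each trans to its ester-bearing neighbour.

Key step: step 5

Assumption: one enantiomer of the template is taken to favour the cyclobutane with (S,S) ester-bearing carbons, because a crown-like ten-membered ring couples the torsion angles at the new α–α' bond and at the dioxolane C-4–C-5 bond; the two diol enantiomers are equally available.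

**Step 1**
Reactants: 1 sinapic acid, (E)-3-(4-hydroxy-3,5-dimethoxyphenyl)prop-2-enoic acid; 2 acetic anhydride
Product: 3 4-O-acetylsinapic acid, (E)-3-(4-acetoxy-3,5-dimethoxyphenyl)prop-2-enoic acid
Conditions: Ac2O (2.5 equiv), pyridine, rt; then H2O
Reagents that add atoms: acetic anhydride (2), CC(=O)OC(C)=O
Why: Pyridine-promoted O-acetylation of a phenol; the acetate blocks self-acylation in step 2 and electron or hydrogen transfer to the excited photocatalyst in step 3, any mixed anhydride at the carboxyl group is hydrolysed on aqueous work-up, and no stereocentre is involved.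

**Step 2**
Reactants: 3 4-O-acetylsinapic acid (2.2 equiv); 4 trans-2,2-dimethyl-1,3-dioxolane-4,5-dimethanol (2,3-O-isopropylidenethreitol, of the enantiomeric series that gives the drawn cyclobutane)
Product: 5 (trans-2,2-dimethyl-1,3-dioxolane-4,5-diyl)bis(methylene) bis[(E)-3-(4-acetoxy-3,5-dimethoxyphenyl)prop-2-enoate]
Conditions: DCC (2.4 equiv), DMAP (10 mol %), CH2Cl2, 0 °C to rt
Reagents that add atoms: none
Why: Steglich esterification of two unhindered primary alcohols with a cinnamic acid; the E-alkenes, the aryl acetates and the acetonide should be inert to carbodiimide and catalytic DMAP at this temperature, and the two template stereocentres are not touched.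

**Step 3**
Reactants: 5 templated bis(4-O-acetylsinapate)
Product: 6 templated δ-truxinate: a ten-membered dilactone in which an all-trans cyclobutane (ester-bearing carbons S,S; aryl-bearing carbons R,R; both aryl groups 4-acetoxy-3,5-dimethoxyphenyl) is bridged through its two vicinal carboxyl groups by the (trans-2,2-dimethyl-1,3-dioxolane-4,5-diyl)bis(methylene) unit
Conditions: fac-Ir(ppy)3 (2 mol %), degassed MeCN (5 mM), blue LEDs (450 nm), rt; chromatography, then crystallisation to a single diastereomer
Reagents that add atoms: none
Why: Visible-light triplet-sensitised intramolecular (2+2) photocycloaddition of a tethered dicinnamate: energy transfer from excited Ir(ppy)3 gives a cinnamate triplet that bonds through its α-carbon to the α-carbon of the tethered partner, the bis-benzylic 1,4-diradical closes with every pair of neighbours trans (head-to-head anti, δ-truxinate pattern), the template decides which pair of alkene faces is joined and so sets the four new centres in the absolute sense, and the alternatives are diastereomers that can be removed by chromatography and crystallisation.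

**Step 4**
Reactants: 6 templated δ-truxinate; 7 methanol
Product: 8 dimethyl (1S,2S,3R,4R)-3,4-bis(4-hydroxy-3,5-dimethoxyphenyl)cyclobutane-1,2-dicarboxylate (all-trans)
Conditions: NaOMe (5 equiv), MeOH, 0 °C to rt; then 1 M aq. HCl to pH 4
Reagents that add atoms: methanol (7), CO
Why: Methoxide-mediated transesterification (Zemplén-type) exchanges the two primary alkyl ester links for methyl esters and strips both aryl acetates in the same operation; the enolisable ester-bearing carbons already hold the thermodynamically preferred all-trans arrangement, and hydroxylated truxinates are known to survive alkaline ester cleavage.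

**Step 5**
Reactants: 8 all-trans cyclobutane diester bis-phenol; 9 water
Product: 12 dimethyl (2R,3R,4R,5R)-2,5-bis(4-hydroxy-3,5-dimethoxyphenyl)oxolane-3,4-dicarboxylate (all-trans), via bis-quinone methide 10 (not isolated), via hydroxy quinone methide 11 (not isolated)
Conditions: Ag2O (2.5 equiv), MeCN, 0 °C, dark, 30 min; filter through Celite; then H2O (MeCN–H2O 4:1), TsOH·H2O (10 mol %), rt
Reagents that add atoms: water (9), O
Why: Proposed new method: Ag2O removes one electron and one proton from each syringyl phenol, and in the resulting bis-phenoxyl the cyclobutane bond between the two aryl-bearing carbons, already weakened by ring strain and double benzylic substitution, lies β to both spin-bearing para carbons and should break in a Grob-like manner to the closed-shell bis-quinone methide 10, whose ester-bearing C–C bond keeps its (S,S) configuration. After the silver is filtered off, acid-catalysed 1,6-addition of water to one quinone methide carbon gives 11, and its new benzylic hydroxyl closes the oxolane ring by a 5-exo-trig oxa-1,6-addition to the second quinone methide, which restores both arenes and forms O-1–C-2 and O-1–C-5. The closest known reaction types are the radical-cation ring opening with 1,3-oxyfunctionalisation of arylcyclopropanes, the aerobic conversion of 1,2-diarylcyclobutane radical cations into 1,2-dioxanes, and the hydration of the same kind of bis-quinone methide in oxidative β–β coupling of sinapate and ferulate esters. C-2 and C-5 are each controlled by the adjacent fixed centre (C-3 and C-4 respectively), because the oxygen nucleophile approaches anti to the ester in the rotamer of least allylic strain, and para-hydroxybenzylic C–O bonds ionise reversibly under the acid catalysis, so minor epimers should drain into the all-trans isomer, the least crowded of the three possible. The step needs cleavage of the diaryl bond in preference to cycloreversion, benzylic C–H loss or tautomerisation of 10; this is served by an excess of surface oxidant that takes both phenols to the phenoxyl stage without a long-lived monoradical, by the cold aprotic first stage and by the acidic water-rich second stage. Because the C-3 and C-4 substituents are esters with no nucleophilic oxygen, the bicyclic furofuran mode of trapping is closed off, and removing the oxidant before 12 appears protects the product phenols.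

**Step 6**
Reactants: 12 all-trans oxolane diester
Product: 13 [(2R,3S,4S,5R)-2,5-bis(4-hydroxy-3,5-dimethoxyphenyl)oxolane-3,4-diyl]dimethanol (CNP0170897.1)
Conditions: LiAlH4 (6 equiv), THF, 0 °C to rt; aq. potassium sodium tartrate, neutral work-up
Reagents that add atoms: none
Why: LiAlH4 reduction of esters to primary alcohols; two further hydride equivalents are consumed by the phenols, the four ring stereocentres are not involved (the descriptors at C-3 and C-4 change from R to S only because CH2OH ranks below C-2 and C-5 whereas CO2Me ranks above them), and the low temperature is meant to keep the benzylic ethers closed.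

**Compound list**

1 | sinapic acid | COc1cc(/C=C/C(=O)O)cc(OC)c1O | starting material
2 | acetic anhydride | CC(=O)OC(C)=O | starting material
3 | 4-O-acetylsinapic acid | COc1cc(/C=C/C(=O)O)cc(OC)c1OC(C)=O | intermediate
4 | trans-2,2-dimethyl-1,3-dioxolane-4,5-dimethanol (one enantiomer; the SMILES of 4–6 omit its stereocentres) | CC1(C)OC(CO)C(CO)O1 | starting material
5 | (trans-2,2-dimethyl-1,3-dioxolane-4,5-diyl)bis(methylene) bis[(E)-3-(4-acetoxy-3,5-dimethoxyphenyl)prop-2-enoate] | CC1(C)OC(COC(=O)/C=C/c2cc(OC)c(OC(C)=O)c(OC)c2)C(COC(=O)/C=C/c2cc(OC)c(OC(C)=O)c(OC)c2)O1 | intermediate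
6 | templated δ-truxinate (ten-membered dilactone; cyclobutane ester carbons S,S, aryl carbons R,R; dioxolane trans) | COc1cc([C@@H]2[C@@H](c3cc(OC)c(OC(C)=O)c(OC)c3)[C@@H]5C(=O)OCC4OC(C)(C)OC4COC(=O)[C@@H]25)cc(OC)c1OC(C)=O | intermediate
7 | methanol | CO | starting material
8 | dimethyl (1S,2S,3R,4R)-3,4-bis(4-hydroxy-3,5-dimethoxyphenyl)cyclobutane-1,2-dicarboxylate | COc1cc([C@@H]2[C@@H](c3cc(OC)c(O)c(OC)c3)[C@H](C(=O)OC)[C@H]2C(=O)OC)cc(OC)c1O | intermediate
9 | water | O | starting material
10 | dimethyl (2S,3S)-2,3-bis[(3,5-dimethoxy-4-oxocyclohexa-2,5-dien-1-ylidene)methyl]butanedioate | COC1=CC(=C[C@H](C(=O)OC)[C@@H](C(=O)OC)C=C2C=C(OC)C(=O)C(OC)=C2)C=C(OC)C1=O | intermediate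
11 | dimethyl (2R,3S)-2-[(R)-hydroxy(4-hydroxy-3,5-dimethoxyphenyl)methyl]-3-[(3,5-dimethoxy-4-oxocyclohexa-2,5-dien-1-ylidene)methyl]butanedioate | COc1cc([C@H](O)[C@H](C(=O)OC)[C@@H](C(=O)OC)C=C2C=C(OC)C(=O)C(OC)=C2)cc(OC)c1O | intermediate
12 | dimethyl (2R,3R,4R,5R)-2,5-bis(4-hydroxy-3,5-dimethoxyphenyl)oxolane-3,4-dicarboxylate | COc1cc([C@@H]2O[C@@H](c3cc(OC)c(O)c(OC)c3)[C@H](C(=O)OC)[C@H]2C(=O)OC)cc(OC)c1O | intermediate
13 | [(2R,3S,4S,5R)-2,5-bis(4-hydroxy-3,5-dimethoxyphenyl)oxolane-3,4-diyl]dimethanol | COc1cc([C@@H]2O[C@@H](c3cc(OC)c(O)c(OC)c3)[C@H](CO)[C@H]2CO)cc(OC)c1O | target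

Total step count: 6. Longest linear sequence: 6 steps (1 to 13).

**Steps most likely to fail**

**Step 5.**
- The one-electron-oxidised cyclobutane may revert to two sinapate units, and their recombination would also erode the enantiomeric purity.
- A benzylic hydrogen may be lost in place of C–C cleavage.
- The opened bis-quinone methide may tautomerise at its acidic α-positions on the basic silver surface.
- The acid stage may drive Friedel–Crafts closure onto a syringyl ring.

The fallback sets out from 1 and returns at 12, using known chemistry only. Fischer esterification of 1 (MeOH, catalytic H2SO4, reflux) gives methyl sinapate F1. One-electron oxidation of F1 with FeCl3 in aqueous acetone (oxidative β–β phenol coupling) joins two molecules at their β-carbons and adds water in the same flask. This gives the all-trans oxolane diester as a racemate, that is 12 together with its mirror image, the (2S,3S,4S,5S)-diester F2. Preparative chromatography on a chiral stationary phase removes F2 and delivers 12.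

**Step 3.**
- The trans-fused ten-membered dilactone is strained, so the diradical may close to cis-fused isomers or fall back to the alkenes.
- Unproductive E/Z isomerisation may dominate.
- Facial selectivity under the template may be poor.

The fallback sets out from 3 and returns at 8. Steglich esterification of 3 with methanol gives methyl 4-O-acetylsinapate F3. F3 is dimerised intermolecularly, without a template, at high concentration under triplet sensitisation, a reaction known to favour head-to-head anti dimers of cinnamates. This gives the racemic all-trans dimer, made up of the (1S,2S,3R,4R)-tetraester F4 and the (1R,2R,3S,4S)-tetraester F5. Separation on a chiral stationary phase provides F4, and NaOMe in MeOH removes its two acetates to give 8.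

**Step 6.**
- Phenoxide-assisted opening of a benzylic C–O bond followed by hydride capture may occur.
- The ring oxygen may undergo β-elimination from an ester enolate.
- The polyphenolic product may be retained on aluminium salts.

The fallback sets out from 12 and returns at 13. Both phenols are silylated (TBSCl, imidazole, DMF) to give the bis(tert-butyldimethylsilyl) ether F6. With no phenoxide present, LiAlH4 in THF reduces the esters to the bis-silylated diol F7. Bu4NF buffered with AcOH in THF then frees the phenols and gives 13.

**Further compounds**

F1 | step 5 | methyl sinapate | COc1cc(/C=C/C(=O)OC)cc(OC)c1O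
F2 | step 5 | dimethyl (2S,3S,4S,5S)-2,5-bis(4-hydroxy-3,5-dimethoxyphenyl)oxolane-3,4-dicarboxylate | COc1cc([C@H]2O[C@H](c3cc(OC)c(O)c(OC)c3)[C@@H](C(=O)OC)[C@@H]2C(=O)OC)cc(OC)c1O
F3 | step 3 | methyl (E)-3-(4-acetoxy-3,5-dimethoxyphenyl)prop-2-enoate | COc1cc(/C=C/C(=O)OC)cc(OC)c1OC(C)=O
F4 | step 3 | dimethyl (1S,2S,3R,4R)-3,4-bis(4-acetoxy-3,5-dimethoxyphenyl)cyclobutane-1,2-dicarboxylate | COc1cc([C@@H]2[C@@H](c3cc(OC)c(OC(C)=O)c(OC)c3)[C@H](C(=O)OC)[C@H]2C(=O)OC)cc(OC)c1OC(C)=O
F5 | step 3 | dimethyl (1R,2R,3S,4S)-3,4-bis(4-acetoxy-3,5-dimethoxyphenyl)cyclobutane-1,2-dicarboxylate | COc1cc([C@H]2[C@H](c3cc(OC)c(OC(C)=O)c(OC)c3)[C@@H](C(=O)OC)[C@@H]2C(=O)OC)cc(OC)c1OC(C)=O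
F6 | step 6 | dimethyl (2R,3R,4R,5R)-2,5-bis[4-(tert-butyldimethylsilyloxy)-3,5-dimethoxyphenyl]oxolane-3,4-dicarboxylate | COc1cc([C@@H]2O[C@@H](c3cc(OC)c(O[Si](C)(C)C(C)(C)C)c(OC)c3)[C@H](C(=O)OC)[C@H]2C(=O)OC)cc(OC)c1O[Si](C)(C)C(C)(C)C
F7 | step 6 | [(2R,3S,4S,5R)-2,5-bis[4-(tert-butyldimethylsilyloxy)-3,5-dimethoxyphenyl]oxolane-3,4-diyl]dimethanol | COc1cc([C@@H]2O[C@@H](c3cc(OC)c(O[Si](C)(C)C(C)(C)C)c(OC)c3)[C@H](CO)[C@H]2CO)cc(OC)c1O[Si](C)(C)C(C)(C)C
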